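**Strategy.** Ring A is closed by a reductive radical [3+3] annulation that makes C2–C3 and C5–C10 (labdane numbering) in one flask. The step exploits the two axial one-carbon groups of ring A: C20 starts as the terminal CH2 of a 2-substituted butadiene (C2, C1, C10, C20) that takes up two hydrogen atoms, and C19 is the carbonyl of an α-methylene-β-acetoxy δ-lactone whose C3 and then C5 accept the two radicals. The lactone (C3–C8, C19) carries the one catalytically set stereocentre, C7, which relays to C5, C10 and C4; ring B (C8, C9) is then closed by chelation-controlled allylation.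

Key step: step 8

Remark: labdane numbering (C1–C20) is used for all intermediates; the carbinol centres made in steps 4 and 11 and the THP acetal carbon are carried as epimer mixtures because they are destroyed later.

Step 1
Reactants: 1 methyl 4,4-dimethoxy-3-oxopentanoate
Product: 2 methyl (3R)-3-hydroxy-4,4-dimethoxypentanoate
Conditions: H2 (50 bar), RuCl2[(S)-BINAP] (0.5 mol %), MeOH, 50 °C
Reagents that add atoms: none
Why: Noyori asymmetric hydrogenation of a β-keto ester, in which the ester-chelated ketone is reduced on one face by the BINAP ruthenium hydride; the (S)-ligand should give the (3R)-carbinol (future C7), the same spatial sense as with methyl acetoacetate.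

Step 2
Reactants: 2 methyl (3R)-3-hydroxy-4,4-dimethoxypentanoate
Product: 3 methyl (3R)-3-{[tert-butyl(dimethyl)silyl]oxy}-4,4-dimethoxypentanoate
Conditions: TBSCl, imidazole, DMF, 40 °C
Reagents that add atoms: tert-butyl(chloro)dimethylsilane, CC(C)(C)[Si](C)(C)Cl
Why: silyl ether protection of the secondary alcohol, so that the ester can be taken to the aldehyde without β-elimination or retro-aldol cleavage.

Step 3
Reactants: 3 methyl (3R)-3-{[tert-butyl(dimethyl)silyl]oxy}-4,4-dimethoxypentanoate
Product: 4 (3R)-3-{[tert-butyl(dimethyl)silyl]oxy}-4,4-dimethoxypentanal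
Conditions: i-Bu2AlH (1.1 equiv), CH2Cl2, −78 °C; Rochelle salt work-up
Reagents that add atoms: none
Why: partial ester reduction, which stops at the aldehyde because the tetrahedral aluminium hemiacetal is stable at low temperature.

Step 4
Reactants: 4 (3R)-3-{[tert-butyl(dimethyl)silyl]oxy}-4,4-dimethoxypentanal
Product: 5 methyl 2-[(3R)-3-{[tert-butyl(dimethyl)silyl]oxy}-1-hydroxy-4,4-dimethoxypentyl]prop-2-enoate
Conditions: methyl acrylate (excess), DABCO (1 equiv), rt
Reagents that add atoms: methyl acrylate, C=CC(=O)OC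
Why: Morita–Baylis–Hillman reaction, which joins C4 to C5 and brings in C3 and C19; the new carbinol (C5) is not controlled because it becomes the leaving group.

Step 5
Reactants: 5 methyl 2-[(3R)-3-{[tert-butyl(dimethyl)silyl]oxy}-1-hydroxy-4,4-dimethoxypentyl]prop-2-enoate
Product: 7 (6R)-6-(1,1-dimethoxyethyl)-4-hydroxy-3-methylideneoxan-2-one, via diol ester 6 (not isolated)
Conditions: Bu4NF (1.2 equiv), THF, 0 °C to rt; aq. NH4Cl
Reagents that add atoms: none
Why: fluoride desilylation followed by lactonisation of the liberated C7 alkoxide onto the methyl ester (6-exo-trig acyl substitution), which gives the α-methylene δ-lactone without touching C7.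

Step 6
Reactants: 7 (6R)-6-(1,1-dimethoxyethyl)-4-hydroxy-3-methylideneoxan-2-one
Product: 8 (6R)-6-(1,1-dimethoxyethyl)-3-methylidene-2-oxooxan-4-yl acetate
Conditions: Ac2O, pyridine, CH2Cl2, 0 °C
Reagents that add atoms: acetic anhydride, CC(=O)OC(C)=O
Why: O-acetylation of the Baylis–Hillman alcohol to install the leaving group on C5, run without DMAP so that the allylic acetate is not transposed.

Step 7
Reactants: 9 3,3-diethoxyprop-1-yne
Product: 10 2-(diethoxymethyl)buta-1,3-diene
Conditions: ethene (1 atm), second-generation Grubbs catalyst [RuCl2(H2IMes)(PCy3)(=CHPh)] (3 mol %), CH2Cl2, rt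
Reagents that add atoms: ethene, C=C
Why: intermolecular enyne (alkyne–ethene) cross-metathesis, which turns the terminal alkyne into a 2-substituted buta-1,3-diene.

Step 8
Reactants: 8 (6R)-6-(1,1-dimethoxyethyl)-3-methylidene-2-oxooxan-4-yl acetate; 10 2-(diethoxymethyl)buta-1,3-diene
Product: 12 (3R,4aS,5S,8aS)-5-(diethoxymethyl)-3-(1,1-dimethoxyethyl)-5-methyloctahydro-1H-isochromen-1-one, via dihydropyranone 11 (not isolated)
Conditions: Fe(acac)3 (30 mol %), PhSiH3 (5 equiv), Na2HPO4, EtOH/THF, 60 °C; 8 added slowly to 10 (2 equiv)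
Reagents that add atoms: none
Why: Proposed new method: the iron hydride formed from Fe(acac)3 and PhSiH3 transfers a hydrogen atom to the terminal CH2 (future C20) of diene 10, the resulting allyl radical adds through its primary terminus C2 to the exocyclic CH2 (C3) of 8, and the α-acyl radical is reduced to the enolate, which expels acetate (E1cB) to give enoate 11; a second hydrogen-atom transfer to C1 of its trisubstituted alkene gives the tertiary C10 radical, which attacks C5 and is then reduced and protonated at C4. The closest known reaction types are the MHAT-initiated Giese coupling of alkenes with acrylates (Fe(acac)3/PhSiH3), including its 6-endo ring closures, and the ionic Lawton α,α'-annulation, which uses a 2-(acyloxymethyl)acrylate unit as a C3/C5 double acceptor in the same way; what is new is the use of a 1,3-diene as a propane-1,3-diyl donor through two successive hydrogen-atom transfers. Only ring A is closed, by a 6-endo-trig radical cyclisation, which is preferred to 5-exo attack on C4 because the nucleophilic tertiary radical is matched with the β-carbon of the unsaturated lactone. C5 is set by attack anti to the 1,1-dimethoxyethyl group on C7 of the half-chair dihydropyranone (trans-4,6 addition), C10 by a chair transition state with the branched CH(OEt)2 group equatorial and the methyl axial, and C4 by protonation to the cis-fused lactone (reset in step 9). The step needs C2-selective capture of the unsymmetrical allyl radical and ring closure faster than intermolecular addition of the C10 radical to a second molecule of 8; the first is secured by the steric difference between the primary and the fully substituted terminus, the second by slow addition of 8 to an excess of 10.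

Step 9
Reactants: 12 (3R,4aS,5S,8aS)-5-(diethoxymethyl)-3-(1,1-dimethoxyethyl)-5-methyloctahydro-1H-isochromen-1-one
Product: 13 (3R,4aR,5S,8aS)-5-(diethoxymethyl)-3-(1,1-dimethoxyethyl)-5,8a-dimethyloctahydro-1H-isochromen-1-one
Conditions: LiN(i-Pr)2 (1.2 equiv), THF, −78 °C; MeI, −78 to −30 °C
Reagents that add atoms: iodomethane, CI
Why: alkylation of the lactone enolate, in which iodomethane should approach C4 from the α-face (equatorial to ring A and anti to the axial C10 methyl), giving the cis-fused lactone with 4α-CH3 and 4β-C19.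

Step 10
Reactants: 13 (3R,4aR,5S,8aS)-5-(diethoxymethyl)-3-(1,1-dimethoxyethyl)-5,8a-dimethyloctahydro-1H-isochromen-1-one
Product: 15 (1S,2S,3S)-2-[(2R)-2-hydroxy-3-oxobutyl]-3-(hydroxymethyl)-1,3-dimethylcyclohexane-1-carbaldehyde, via diol bis-acetal 14 (not isolated)
Conditions: LiAlH4, THF, 0 to 40 °C; then 2 M aq. HCl/THF, rt
Reagents that add atoms: water, O
Why: hydride reduction of the lactone to the 7,19-diol, then acid hydrolysis (oxocarbenium mechanism) of the acetal and the ketal to the C9 aldehyde and the C8 ketone; no stereocentre is touched, and the product is expected to sit partly as the 7-O lactol.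

Step 11
Reactants: 15 (1S,2S,3S)-2-[(2R)-2-hydroxy-3-oxobutyl]-3-(hydroxymethyl)-1,3-dimethylcyclohexane-1-carbaldehyde
Product: 16 (3R)-3-hydroxy-4-[(1S,2S,6S)-2-(1-hydroxyprop-2-en-1-yl)-6-(hydroxymethyl)-2,6-dimethylcyclohexyl]butan-2-one
Conditions: bromoethene, CrCl2 (6 equiv), NiCl2 (2 mol %), DMF/THF, rt
Reagents that add atoms: bromoethene, C=CBr
Why: Nozaki–Hiyama–Kishi vinylation, in which the vinylchromium reagent adds to the aldehyde and leaves the ketone and the free hydroxyls alone; the new C9 carbinol is not controlled because it is ionised in step 12.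

Step 12
Reactants: 16 (3R)-3-hydroxy-4-[(1S,2S,6S)-2-(1-hydroxyprop-2-en-1-yl)-6-(hydroxymethyl)-2,6-dimethylcyclohexyl]butan-2-one
Product: 17 (4S,5R,7R,8S,9R,10S)-13,14,15,16-tetranorlabd-11-ene-7,8,19-triol
Conditions: Pd(PPh3)4 (5 mol %), InI (2.5 equiv), THF, rt to 40 °C
Reagents that add atoms: none
Why: palladium-catalysed umpolung (Barbier-type) allylation, in which the π-allylpalladium complex from the allylic alcohol is reduced by InI to an allylindium that adds through its γ-carbon C9 to the C8 ketone in a chair transition state with indium chelated between the 7α-hydroxyl and the carbonyl oxygen, so that ring B closes as a trans-decalin with 8α-OH cis to 7α-OH, the 8-methyl axial and the C9 vinyl group equatorial (9β).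

Step 13
Reactants: 17 (4S,5R,7R,8S,9R,10S)-13,14,15,16-tetranorlabd-11-ene-7,8,19-triol
Product: 19 (4S,5R,7R,8S,9R,10S)-labda-13(16),14-diene-7,8,19-triol, via alkylborane 18 (not isolated)
Conditions: 9-BBN-H (5 equiv), THF, rt; then 2-chlorobuta-1,3-diene, Pd(OAc)2 (5 mol %), SPhos (10 mol %), aq. K3PO4, 60 °C
Reagents that add atoms: 2-chlorobuta-1,3-diene, C=CC(Cl)=C
Why: anti-Markovnikov hydroboration of the vinyl group followed by B-alkyl Suzuki–Miyaura coupling with the alkenyl chloride, which forms C12–C13 and completes the 2-substituted diene without touching a stereocentre.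

Step 14
Reactants: 20 4-(oxan-2-yloxy)benzaldehyde; 21 methyl 2-[bis(2,2,2-trifluoroethoxy)phosphoryl]acetate
Product: 22 methyl (2Z)-3-[4-(oxan-2-yloxy)phenyl]prop-2-enoate
Conditions: KN(SiMe3)2, 18-crown-6, THF, −78 °C
Reagents that add atoms: none
Why: Still–Gennari olefination, in which the electron-poor phosphonate makes elimination from the kinetic syn adduct fast and should give the Z-alkene.

Step 15
Reactants: 22 methyl (2Z)-3-[4-(oxan-2-yloxy)phenyl]prop-2-enoate
Product: 23 (2Z)-3-[4-(oxan-2-yloxy)phenyl]prop-2-enoic acid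
Conditions: LiOH, THF/H2O, rt; dilute H3PO4 to pH 4
Reagents that add atoms: lithium hydroxide, [Li+].[OH-]
Why: ester saponification (acyl substitution by hydroxide) under conditions that leave the base-stable THP ether and the Z-alkene intact.

Step 16
Reactants: 19 (4S,5R,7R,8S,9R,10S)-labda-13(16),14-diene-7,8,19-triol; 23 (2Z)-3-[4-(oxan-2-yloxy)phenyl]prop-2-enoic acid
Product: 24 (4S,5R,7R,8S,9R,10S)-7,8-dihydroxylabda-13(16),14-dien-19-yl (2Z)-3-[4-(oxan-2-yloxy)phenyl]prop-2-enoate
Conditions: EDC·HCl, DMAP (0.2 equiv), CH2Cl2, 0 °C to rt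
Reagents that add atoms: none
Why: Steglich-type carbodiimide esterification, in which the primary C19 hydroxyl should react in preference to the axial secondary 7-OH (flanked by the tertiary carbinol) and the tertiary 8-OH.

Step 17
Reactants: 24 (4S,5R,7R,8S,9R,10S)-7,8-dihydroxylabda-13(16),14-dien-19-yl (2Z)-3-[4-(oxan-2-yloxy)phenyl]prop-2-enoate
Product: 25 (4S,5R,7R,8S,9R,10S)-7,8-dihydroxylabda-13(16),14-dien-19-yl (2Z)-3-(4-hydroxyphenyl)prop-2-enoate
Conditions: PPTS (0.1 equiv), EtOH, 45 °C
Reagents that add atoms: none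
Why: acid-catalysed transacetalisation to ethanol removes the THP group under conditions mild enough for the Z-cinnamate, the 1,3-diene and the tertiary alcohol.

**Compound list**

1 | methyl 4,4-dimethoxy-3-oxopentanoate | CC(OC)(OC)C(=O)CC(=O)OC | starting material
2 | methyl (3R)-3-hydroxy-4,4-dimethoxypentanoate | CC(OC)(OC)[C@H](O)CC(=O)OC | intermediate
3 | methyl (3R)-3-{[tert-butyl(dimethyl)silyl]oxy}-4,4-dimethoxypentanoate | CC(OC)(OC)[C@H](O[Si](C)(C)C(C)(C)C)CC(=O)OC | intermediate
4 | (3R)-3-{[tert-butyl(dimethyl)silyl]oxy}-4,4-dimethoxypentanal | CC(OC)(OC)[C@H](O[Si](C)(C)C(C)(C)C)CC=O | intermediate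
5 | methyl 2-[(3R)-3-{[tert-butyl(dimethyl)silyl]oxy}-1-hydroxy-4,4-dimethoxypentyl]prop-2-enoate (both C1' epimers) | CC(OC)(OC)[C@H](O[Si](C)(C)C(C)(C)C)CC(O)C(=C)C(=O)OC | intermediate
6 | methyl 2-[(3R)-1,3-dihydroxy-4,4-dimethoxypentyl]prop-2-enoate (diol ester, not isolated) | CC(OC)(OC)[C@H](O)CC(O)C(=C)C(=O)OC | intermediate
7 | (6R)-6-(1,1-dimethoxyethyl)-4-hydroxy-3-methylideneoxan-2-one (both C4 epimers) | CC(OC)(OC)[C@H]1CC(O)C(=C)C(=O)O1 | intermediate
8 | (6R)-6-(1,1-dimethoxyethyl)-3-methylidene-2-oxooxan-4-yl acetate (both C4 epimers) | CC(OC)(OC)[C@H]1CC(OC(C)=O)C(=C)C(=O)O1 | intermediate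
9 | 3,3-diethoxyprop-1-yne | C#CC(OCC)OCC | starting material
10 | 2-(diethoxymethyl)buta-1,3-diene | C=CC(=C)C(OCC)OCC | intermediate
11 | (6R)-3-[(3Z)-5,5-diethoxy-4-methylpent-3-en-1-yl]-6-(1,1-dimethoxyethyl)-5,6-dihydro-2H-pyran-2-one (dihydropyranone, not isolated; alkene geometry inconsequential) | CC(OC)(OC)[C@H]1CC=C(CC/C=C(/C)C(OCC)OCC)C(=O)O1 | intermediate
12 | (3R,4aS,5S,8aS)-5-(diethoxymethyl)-3-(1,1-dimethoxyethyl)-5-methyloctahydro-1H-isochromen-1-one (cis-fused 19,7-lactone; 5α-H, 10β-CH3, 4α-H) | CC(OC)(OC)[C@H]1C[C@H]2[C@H](CCC[C@]2(C)C(OCC)OCC)C(=O)O1 | intermediate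
13 | (3R,4aR,5S,8aS)-5-(diethoxymethyl)-3-(1,1-dimethoxyethyl)-5,8a-dimethyloctahydro-1H-isochromen-1-one (4α-CH3) | CC(OC)(OC)[C@H]1C[C@H]2[C@](C)(CCC[C@]2(C)C(OCC)OCC)C(=O)O1 | intermediate
14 | (2R)-1-[(1S,2S,6S)-2-(diethoxymethyl)-6-(hydroxymethyl)-2,6-dimethylcyclohexyl]-3,3-dimethoxybutan-2-ol (diol bis-acetal, not isolated) | CC(OC)(OC)[C@H](O)C[C@H]1[C@@](C)(CO)CCC[C@]1(C)C(OCC)OCC | intermediate
15 | (1S,2S,3S)-2-[(2R)-2-hydroxy-3-oxobutyl]-3-(hydroxymethyl)-1,3-dimethylcyclohexane-1-carbaldehyde (open form; in equilibrium with the 7-O lactol) | CC(=O)[C@H](O)C[C@H]1[C@@](C)(CO)CCC[C@]1(C)C=O | intermediate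
16 | (3R)-3-hydroxy-4-[(1S,2S,6S)-2-(1-hydroxyprop-2-en-1-yl)-6-(hydroxymethyl)-2,6-dimethylcyclohexyl]butan-2-one (both C9 epimers) | CC(=O)[C@H](O)C[C@H]1[C@@](C)(CO)CCC[C@]1(C)C(O)C=C | intermediate
17 | (4S,5R,7R,8S,9R,10S)-13,14,15,16-tetranorlabd-11-ene-7,8,19-triol (7α,8α-diol, 9β-vinyl) | C=C[C@H]1[C@](C)(O)[C@H](O)C[C@H]2[C@@](C)(CO)CCC[C@@]21C | intermediate
18 | 9-[(4S,5R,7R,8S,9R,10S)-7,8,19-trihydroxy-13,14,15,16-tetranorlabdan-12-yl]-9-borabicyclo[3.3.1]nonane (alkylborane, not isolated; hydroxyls drawn free) | C1CCC2CCCC1B2CC[C@H]1[C@](C)(O)[C@H](O)C[C@H]2[C@@](C)(CO)CCC[C@@]21C | intermediate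
19 | (4S,5R,7R,8S,9R,10S)-labda-13(16),14-diene-7,8,19-triol | C=CC(=C)CC[C@H]1[C@](C)(O)[C@H](O)C[C@H]2[C@@](C)(CO)CCC[C@@]21C | intermediate
20 | 4-(oxan-2-yloxy)benzaldehyde (racemic acetal) | O=Cc1ccc(OC2CCCCO2)cc1 | starting material
21 | methyl 2-[bis(2,2,2-trifluoroethoxy)phosphoryl]acetate | COC(=O)CP(=O)(OCC(F)(F)F)OCC(F)(F)F | starting material
22 | methyl (2Z)-3-[4-(oxan-2-yloxy)phenyl]prop-2-enoate | COC(=O)/C=C\c1ccc(OC2CCCCO2)cc1 | intermediate
23 | (2Z)-3-[4-(oxan-2-yloxy)phenyl]prop-2-enoic acid | OC(=O)/C=C\c1ccc(OC2CCCCO2)cc1 | intermediate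
24 | (4S,5R,7R,8S,9R,10S)-7,8-dihydroxylabda-13(16),14-dien-19-yl (2Z)-3-[4-(oxan-2-yloxy)phenyl]prop-2-enoate | C=CC(=C)CC[C@H]1[C@](C)(O)[C@H](O)C[C@H]2[C@@](C)(COC(=O)/C=C\c3ccc(OC4CCCCO4)cc3)CCC[C@@]21C | intermediate
25 | (4S,5R,7R,8S,9R,10S)-7,8-dihydroxylabda-13(16),14-dien-19-yl (2Z)-3-(4-hydroxyphenyl)prop-2-enoate | C=CC(=C)CC[C@H]1[C@](C)(O)[C@H](O)C[C@H]2[C@@](C)(COC(=O)/C=C\c3ccc(O)cc3)CCC[C@@]21C | target

**Step count.** Total: 17 steps. Longest linear sequence: 14 steps (steps 1–6, 8–13, 16, 17).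

**Steps most likely to fail**

Step 8 (proposed new method). The allyl radical may be reduced to the alkene before it adds to 8. The acetate may fail to leave if the α-acyl radical is quenched by hydrogen instead of being reduced to the enolate. The C10 radical may add to a second molecule of 8 instead of cyclising. Facial selectivity at C10 may be poor. The fallback sets out from 8 and 10 and comes back at 12, and it makes the two bonds in separate, known operations. Diene 10 is hydroborated with 9-BBN-H at the terminal carbon of its monosubstituted vinyl group to give 9-[3-(diethoxymethyl)but-3-en-1-yl]-9-borabicyclo[3.3.1]nonane F1. Copper-catalysed allyl–alkyl coupling of this borane with acetate 8 (CuCl, KOt-Bu, THF) is an SN2′ substitution at the exocyclic CH2 with loss of acetate. It forms C2–C3 and gives (6R)-3-[4-(diethoxymethyl)pent-4-en-1-yl]-6-(1,1-dimethoxyethyl)-5,6-dihydro-2H-pyran-2-one F2. A hydrogen-atom-transfer radical conjugate cyclisation of its 1,1-disubstituted alkene (Fe(acac)3, PhSiH3, EtOH) then forms C5–C10 and gives 12.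

Step 12. The free allylic alcohol may not ionise to the π-allylpalladium complex. The allylindium may be protonated before it cyclises. The ketone face may be chosen without chelation, which would give the 8-epimer. The fallback sets out from 15 (step 11 is skipped) and comes back at 17, and it replaces the allylmetal by a Lewis-acid allylsilane cyclisation. Aldehyde-selective Wittig reaction of 15 with Ph3P=CHCH2SiMe3 at −78 °C gives the allylsilane 7α,19-dihydroxy-12-(trimethylsilyl)-8,9-seco-13,14,15,16-tetranorlabd-9(11)-en-8-one F3. Intramolecular Hosomi–Sakurai reaction (TiCl4, CH2Cl2, −78 °C), with titanium chelated between the 7-oxygen and the C8 carbonyl, closes ring B through C9 and gives 17.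

Step 13. Oxidative addition to the alkenyl chloride may be slow. The alkylborane may be protodeboronated by the free hydroxyls. Chloroprene may polymerise at 60 °C. The fallback sets out from 17 and comes back at 19, and it forms C12–C13 by copper-catalysed sp3–sp2 coupling of an alkyl iodide instead. The 7,8-diol is protected with 2,2-dimethoxypropane/PPTS as the acetonide (4S,5R,7R,8S,9R,10S)-7,8-(isopropylidenedioxy)-13,14,15,16-tetranorlabd-11-en-19-ol F4, which blocks ether formation between O8 and C12. Hydroboration–oxidation (9-BBN-H; NaOH, H2O2) gives 7,8-(isopropylidenedioxy)-13,14,15,16-tetranorlabdane-12,19-diol F5. Iodination of the unhindered primary alcohol (I2, PPh3, imidazole) gives 12-iodo-7,8-(isopropylidenedioxy)-13,14,15,16-tetranorlabdan-19-ol F6. Coupling with buta-1,3-dien-2-ylmagnesium chloride (from 2-chlorobuta-1,3-diene, Mg and cat. ZnCl2) and Li2CuCl4 gives 7,8-(isopropylidenedioxy)labda-13(16),14-dien-19-ol F7. Aqueous acetic acid at 40 °C removes the acetonide and gives 19.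

Further compounds

F1 | step 8 | 9-[3-(diethoxymethyl)but-3-en-1-yl]-9-borabicyclo[3.3.1]nonane | C=C(CCB1C2CCCC1CCC2)C(OCC)OCC
F2 | step 8 | (6R)-3-[4-(diethoxymethyl)pent-4-en-1-yl]-6-(1,1-dimethoxyethyl)-5,6-dihydro-2H-pyran-2-one | CC(OC)(OC)[C@H]1CC=C(CCCC(=C)C(OCC)OCC)C(=O)O1
F3 | step 12 | 7α,19-dihydroxy-12-(trimethylsilyl)-8,9-seco-13,14,15,16-tetranorlabd-9(11)-en-8-one (alkene isomers) | CC(=O)[C@H](O)C[C@H]1[C@@](C)(CO)CCC[C@]1(C)C=CC[Si](C)(C)C
F4 | step 13 | (4S,5R,7R,8S,9R,10S)-7,8-(isopropylidenedioxy)-13,14,15,16-tetranorlabd-11-en-19-ol | C=C[C@H]1[C@]3(C)OC(C)(C)O[C@@H]3C[C@H]2[C@@](C)(CO)CCC[C@@]21C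
F5 | step 13 | 7,8-(isopropylidenedioxy)-13,14,15,16-tetranorlabdane-12,19-diol | OCC[C@H]1[C@]3(C)OC(C)(C)O[C@@H]3C[C@H]2[C@@](C)(CO)CCC[C@@]21C
F6 | step 13 | 12-iodo-7,8-(isopropylidenedioxy)-13,14,15,16-tetranorlabdan-19-ol | ICC[C@H]1[C@]3(C)OC(C)(C)O[C@@H]3C[C@H]2[C@@](C)(CO)CCC[C@@]21C
F7 | step 13 | 7,8-(isopropylidenedioxy)labda-13(16),14-dien-19-ol | C=CC(=C)CC[C@H]1[C@]3(C)OC(C)(C)O[C@@H]3C[C@H]2[C@@](C)(CO)CCC[C@@]21C
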